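**Retrosynthetic overview**
1. The acid 26 comes from its methyl ester and silyl ethers; the C6 carbinol and C5–H come from a C6 ethyl enol ether (hydrolysis, then hydride from the α-face).
2. Side chain: C11–C12 by γ-alkylation of the methyl acetoacetate dianion with a C11 allylic bromide; the (13E)-enoate by enol phosphate/methylcuprate exchange.
3. Key disconnection: ring B (C5–C10) by Diels–Alder addition of methyl but-2-ynoate to the ring A 2-ethoxydiene 11, forming C7–C8 and C9–C10. The feature used is ring B's tetrasubstituted C8=C9 double bond next to quaternary C10, with oxygen on C6.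
4. Diene 11 from 2-methylcyclohexane-1,3-dione: hydroxymethylation, chelation-controlled asymmetric hydrogenation (sets C3 and C4), silylation, C10 methylation, enol triflate, Stille coupling.
5. Ring order: ring A is carried from the dione; ring B is formed in the key step.

Key step: step 7

Remark: labdane numbering is used (ring A = C1–C5, C10; ring B = C5–C10; C17 on C8, C18 = 4α-methyl, C19 = 4β-CH2O, C20 on C10, C11 on C9). α/β refer to the usual drawing with the C10 methyl β. The target is taken as drawn, (3R,4S,5R,6R,10S,13E), that is 3α,6β,19-trihydroxylabda-8,13E-dien-15-oic acid.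

**Route**

Step 1
Reactants: 1 2-methylcyclohexane-1,3-dione; 2 formaldehyde (37% aqueous)
Product: 3 2-(hydroxymethyl)-2-methylcyclohexane-1,3-dione
Conditions: 37% aq. CH2O, H2O, 25 °C
Reagents that add atoms: none
Why: Aldol hydroxymethylation of the acidic, enolised 1,3-dione at C2 with formaldehyde should give the achiral quaternary diketo alcohol, which already holds C4 and C19 and has no stereocenter.

Step 2
Reactants: 3 2-(hydroxymethyl)-2-methylcyclohexane-1,3-dione
Product: 4 (2S,3R)-3-hydroxy-2-(hydroxymethyl)-2-methylcyclohexan-1-one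
Conditions: H2 (50 atm), [RuCl(p-cymene)((R)-BINAP)]Cl (1 mol %), MeOH, 35 °C, stopped after 1 equiv H2
Reagents that add atoms: none
Why: Noyori asymmetric hydrogenation of a β-hydroxy ketone, in which the C19 hydroxyl and one carbonyl chelate ruthenium so that hydride reaches that carbonyl from the face of the CH2OH arm (C3–OH trans to C19, as in the trans-selective hydrogenation of cyclic 2-alkoxycarbonyl ketones), while the (R)-BINAP ligand, which gives (R)-carbinols from β-functionalised ketones, thereby decides which enantiotopic carbonyl is reduced, so that C3 (R) and C4 (S) are set together.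

Step 3
Reactants: 4 (2S,3R)-3-hydroxy-2-(hydroxymethyl)-2-methylcyclohexan-1-one
Product: 5 (2S,3R)-3-[(tert-butyldimethylsilyl)oxy]-2-{[(tert-butyldimethylsilyl)oxy]methyl}-2-methylcyclohexan-1-one
Conditions: TBSOTf, 2,6-lutidine, CH2Cl2, −78 → 0 °C
Reagents that add atoms: tert-butyldimethylsilyl trifluoromethanesulfonate, CC(C)(C)[Si](C)(C)OS(=O)(=O)C(F)(F)F
Why: Silylation with the silyl triflate and a hindered pyridine base should protect the primary C19 hydroxyl and the hindered secondary C3 hydroxyl in one operation without retro-aldol cleavage and without touching the stereocenters.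

Step 4
Reactants: 5 (2S,3R)-3-[(tert-butyldimethylsilyl)oxy]-2-{[(tert-butyldimethylsilyl)oxy]methyl}-2-methylcyclohexan-1-one
Product: 7 (2S,3R,6RS)-3-[(tert-butyldimethylsilyl)oxy]-2-{[(tert-butyldimethylsilyl)oxy]methyl}-2,6-dimethylcyclohexan-1-one, via lithium enolate 6 (not isolated)
Conditions: LiN(iPr)2, THF, −78 °C; MeI, −78 → −20 °C
Reagents that add atoms: iodomethane, CI
Why: Deprotonation can only occur at the single α-methylene (C10), and C-methylation of the lithium enolate (enolate alkylation) installs C20, the configuration of the new center being irrelevant because C10 becomes trigonal in the next step.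

Step 5
Reactants: 7 (2S,3R,6RS)-3-[(tert-butyldimethylsilyl)oxy]-2-{[(tert-butyldimethylsilyl)oxy]methyl}-2,6-dimethylcyclohexan-1-one
Product: 9 (5R,6S)-5-[(tert-butyldimethylsilyl)oxy]-6-{[(tert-butyldimethylsilyl)oxy]methyl}-2,6-dimethylcyclohex-1-en-1-yl trifluoromethanesulfonate, via potassium enolate 8 (not isolated)
Conditions: KN(SiMe3)2, THF, −78 → 0 °C; PhNTf2, −78 → 25 °C
Reagents that add atoms: N-phenylbis(trifluoromethanesulfonimide), O=S(=O)(N(c1ccccc1)S(=O)(=O)C(F)(F)F)C(F)(F)F
Why: The only remaining α-hydrogen is on C10, so the enolate is necessarily the tetrasubstituted C5=C10 enolate, which the triflimide traps on oxygen (enol triflate formation), erasing the C10 center.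

Step 6
Reactants: 9 (5R,6S)-5-[(tert-butyldimethylsilyl)oxy]-6-{[(tert-butyldimethylsilyl)oxy]methyl}-2,6-dimethylcyclohex-1-en-1-yl trifluoromethanesulfonate; 10 tributyl(1-ethoxyvinyl)stannane
Product: 11 tert-butyl({(1S,6R)-6-[(tert-butyldimethylsilyl)oxy]-2-(1-ethoxyethenyl)-1,3-dimethylcyclohex-2-en-1-yl}methoxy)dimethylsilane (ring A 2-ethoxydiene)
Conditions: Pd(PPh3)4 (10 mol %), CuCl, LiCl, DMSO, 60 °C
Reagents that add atoms: none
Why: Stille coupling of the enol triflate with the α-ethoxyvinylstannane, run with CuCl and LiCl to speed transmetalation at the hindered tetrasubstituted triflate, should give the 2-ethoxydiene with the C5=C10 geometry fixed by the ring, provided that work-up and chromatography are kept basic to preserve the enol ether.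

Step 7
Reactants: 11 ring A 2-ethoxydiene; 12 methyl but-2-ynoate
Product: 13 methyl (5S,6R,8aS)-6-[(tert-butyldimethylsilyl)oxy]-5-{[(tert-butyldimethylsilyl)oxy]methyl}-4-ethoxy-2,5,8a-trimethyl-3,5,6,7,8,8a-hexahydronaphthalene-1-carboxylate
Conditions: 12 (8 equiv), BHT, K2CO3, toluene, 140 °C, sealed tube
Reagents that add atoms: none
Why: A thermal, normal-electron-demand intermolecular Diels–Alder reaction: the ethoxy group on C6 raises the diene HOMO and puts its largest coefficient on C7, which bonds to the methyl-bearing β-carbon of the ynoate (C8) in an asynchronous concerted transition state while C10 bonds to the ester-bearing carbon (C9). The closest known reactions are the cycloadditions of 2,6,6-trimethyl-1-vinylcyclohexene-type dienes and of 2-alkoxy- or 2-silyloxybutadienes with acetylenic esters. Ring B closes by the [4+2] cycloaddition itself, both new bonds forming suprafacially on the diene, and the resulting cyclohexa-1,4-diene cannot aromatise because C10 is quaternary. The new stereocenter C10 is controlled by C3 and C4: in the half-chair of ring A the two silyloxy-bearing groups should stand trans-diaxial to avoid a gauche contact, which leaves the C4 methyl in the diene plane and the C19 silyloxymethyl group perpendicular on the β-face, so the alkyne adds to the α-face and the inside methyl on C10 (C20) is turned to the β-face, cis to C19 (10S). The step needs regioselectivity, which the 2-ethoxy group and the disubstituted C10 terminus both favour, π-facial selectivity, which rests on the trans-diaxial bis-silyl ether, and a cycloaddition faster than the [1,5]-hydrogen shift from C20 to C7, for which the cisoid preference of the 2-substituted diene and the excess of dienophile are relied on.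

Step 8
Reactants: 13 bicyclic dienyl ester
Product: 14 C11 allylic alcohol (13 with CO2Me reduced to CH2OH; 3α-OTBS, 4β-CH2OTBS, 10β-methyl, 6-ethoxy-5,8-diene)
Conditions: iBu2AlH, toluene, −78 → 0 °C
Reagents that add atoms: none
Why: Reduction of the hindered conjugated ester with excess diisobutylaluminium hydride should give the C11 allylic alcohol (ester to alcohol reduction), the enol ether and the silyl ethers being inert to the hydride.

Step 9
Reactants: 14 C11 allylic alcohol
Product: 16 C11 allylic bromide (14 with CH2OH replaced by CH2Br), via allylic mesylate 15 (not isolated)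
Conditions: MsCl, Et3N, CH2Cl2, −40 °C; LiBr, THF, 0 °C
Reagents that add atoms: lithium bromide, [Li+].[Br-]
Why: Mesylation under basic conditions followed by SN2 displacement by bromide at the primary allylic carbon should give the bromide without acid, so the enol ether survives, and attack at the fully substituted C8 is sterically disfavoured.

Step 10
Reactants: 16 C11 allylic bromide; 17 methyl acetoacetate
Product: 19 methyl 3α,19-bis(tert-butyldimethylsilyloxy)-6-ethoxy-13-oxo-16-norlabda-5,8-dien-15-oate, via acetoacetate dianion 18 (not isolated)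
Conditions: 17, NaH, THF, 0 °C; n-BuLi, 0 °C; 16, 0 → 25 °C; aq. NH4Cl
Reagents that add atoms: none
Why: The dianion of methyl acetoacetate reacts at its more nucleophilic terminal carbon with the allylic bromide (acetoacetate dianion γ-alkylation), forming the C11–C12 bond and bringing in C12 to C15 as a β-keto ester.

Step 11
Reactants: 19 β-keto ester
Product: 21 methyl (13Z)-3α,19-bis(tert-butyldimethylsilyloxy)-13-(diethoxyphosphoryloxy)-6-ethoxy-16-norlabda-5,8,13-trien-15-oate, via sodium enolate 20 (not isolated)
Conditions: NaH, Et2O, 0 °C; ClP(O)(OEt)2, 0 → 25 °C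
Reagents that add atoms: diethyl chlorophosphate, CCOP(=O)(Cl)OCC
Why: The sodium enolate of the β-keto ester is held in the chelated Z form, so O-phosphorylation should give the (Z)-enol phosphate with the phosphate cis to the ester (enol phosphate formation).

Step 12
Reactants: 21 (Z)-enol phosphate
Product: 22 methyl (13E)-3α,19-bis(tert-butyldimethylsilyloxy)-6-ethoxylabda-5,8,13-trien-15-oate
Conditions: Me2CuLi (MeLi, CuI), Et2O, −78 → −45 °C
Reagents that add atoms: lithium dimethylcuprate, [Li+].C[Cu-]C (made in the flask from methyllithium, [Li]C, and CuI)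
Why: The cuprate replaces the phosphate by methyl with retention of the double-bond geometry (addition–elimination at a β-phosphoryloxy enoate), so C16 ends cis to the ester and the chain trans to it, which is the (13E)-enoate.

Step 13
Reactants: 22 (13E)-enoate enol ether
Product: 23 methyl (13E)-3α,19-bis(tert-butyldimethylsilyloxy)-6-oxo-5α-labda-8,13-dien-15-oate
Conditions: oxalic acid (cat.), THF/H2O, 25 °C
Reagents that add atoms: water, O
Why: Mild acid hydrolysis of the enol ether, as for Birch-type 1-alkoxycyclohexa-1,4-dienes, protonates C5 and releases the C6 ketone without moving the C8=C9 double bond into conjugation, the proton entering from the α-face because the β-face of C5 is flanked by the axial C10 methyl and the axial C19 silyloxymethyl group, which gives the trans ring fusion (5R) that is also the more stable epimer of this enolisable center.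

Step 14
Reactants: 23 C6 ketone
Product: 24 methyl (13E)-3α,19-bis(tert-butyldimethylsilyloxy)-6β-hydroxylabda-8,13-dien-15-oate
Conditions: NaBH4, MeOH, 0 °C
Reagents that add atoms: none
Why: Borohydride reduction of the C6 ketone should occur by hydride attack from the α-face, the β-face being closed by the syn-axial C10 methyl and C19 substituent, which gives the axial 6β-alcohol (6R) as in reductions of 6-oxo steroids and 6-oxo drimanes, while the β,β-disubstituted enoate is left untouched.

Step 15
Reactants: 24 6β-alcohol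
Product: 25 methyl (13E)-3α,6β,19-trihydroxylabda-8,13-dien-15-oate
Conditions: HF·pyridine, pyridine/THF, 0 → 25 °C
Reagents that add atoms: none
Why: Fluoride-induced cleavage of both silyl ethers (desilylation) with buffered HF·pyridine should free the primary C19 and the hindered axial C3 hydroxyls without touching the ester, the trisubstituted enoate or the stereocenters.

Step 16
Reactants: 25 triol methyl ester
Product: 26 (13E)-3α,6β,19-trihydroxylabda-8,13-dien-15-oic acid (3R,4S,5R,6R,10S), the target
Conditions: LiOH, THF/MeOH/H2O, 40 °C; 1 M HCl to pH 3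
Reagents that add atoms: lithium hydroxide, [Li+].[OH-]
Why: Saponification of the methyl ester followed by careful acidification should give the acid without isomerising the (13E) double bond or dehydrating the non-allylic secondary alcohols.

**Compound list**
1 | 2-methylcyclohexane-1,3-dione | CC1C(=O)CCCC1=O | starting material
2 | formaldehyde (37% aqueous) | C=O | starting material
3 | 2-(hydroxymethyl)-2-methylcyclohexane-1,3-dione | CC1(CO)C(=O)CCCC1=O | intermediate
4 | (2S,3R)-3-hydroxy-2-(hydroxymethyl)-2-methylcyclohexan-1-one (OH trans to CH2OH) | O=C1CCC[C@@H](O)[C@]1(C)CO | intermediate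
5 | (2S,3R)-3-[(tert-butyldimethylsilyl)oxy]-2-{[(tert-butyldimethylsilyl)oxy]methyl}-2-methylcyclohexan-1-one | O=C1CCC[C@@H](O[Si](C)(C)C(C)(C)C)[C@]1(C)CO[Si](C)(C)C(C)(C)C | intermediate
6 | lithium enolate of 5 (C5–O, C5=C10) | [Li+].[O-]C1=CCC[C@@H](O[Si](C)(C)C(C)(C)C)[C@]1(C)CO[Si](C)(C)C(C)(C)C | intermediate
7 | (2S,3R,6RS)-3-[(tert-butyldimethylsilyl)oxy]-2-{[(tert-butyldimethylsilyl)oxy]methyl}-2,6-dimethylcyclohexan-1-one (both C6 epimers) | O=C1C(C)CC[C@@H](O[Si](C)(C)C(C)(C)C)[C@]1(C)CO[Si](C)(C)C(C)(C)C | intermediate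
8 | potassium enolate of 7 (tetrasubstituted) | [K+].[O-]C1=C(C)CC[C@@H](O[Si](C)(C)C(C)(C)C)[C@]1(C)CO[Si](C)(C)C(C)(C)C | intermediate
9 | (5R,6S)-5-[(tert-butyldimethylsilyl)oxy]-6-{[(tert-butyldimethylsilyl)oxy]methyl}-2,6-dimethylcyclohex-1-en-1-yl trifluoromethanesulfonate | CC1=C(OS(=O)(=O)C(F)(F)F)[C@@](C)(CO[Si](C)(C)C(C)(C)C)[C@H](O[Si](C)(C)C(C)(C)C)CC1 | intermediate
10 | tributyl(1-ethoxyvinyl)stannane | CCCC[Sn](CCCC)(CCCC)C(=C)OCC | starting material
11 | tert-butyl({(1S,6R)-6-[(tert-butyldimethylsilyl)oxy]-2-(1-ethoxyethenyl)-1,3-dimethylcyclohex-2-en-1-yl}methoxy)dimethylsilane (ring A 2-ethoxydiene) | CC1=C(C(=C)OCC)[C@@](C)(CO[Si](C)(C)C(C)(C)C)[C@H](O[Si](C)(C)C(C)(C)C)CC1 | intermediate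
12 | methyl but-2-ynoate | CC#CC(=O)OC | starting material
13 | methyl (5S,6R,8aS)-6-[(tert-butyldimethylsilyl)oxy]-5-{[(tert-butyldimethylsilyl)oxy]methyl}-4-ethoxy-2,5,8a-trimethyl-3,5,6,7,8,8a-hexahydronaphthalene-1-carboxylate | CC1=C(C(=O)OC)[C@@]2(C)CC[C@@H](O[Si](C)(C)C(C)(C)C)[C@](C)(CO[Si](C)(C)C(C)(C)C)C2=C(OCC)C1 | intermediate
14 | C11 allylic alcohol (13 with CO2Me as CH2OH) | CC1=C(CO)[C@@]2(C)CC[C@@H](O[Si](C)(C)C(C)(C)C)[C@](C)(CO[Si](C)(C)C(C)(C)C)C2=C(OCC)C1 | intermediate
15 | C11 allylic mesylate | CC1=C(COS(C)(=O)=O)[C@@]2(C)CC[C@@H](O[Si](C)(C)C(C)(C)C)[C@](C)(CO[Si](C)(C)C(C)(C)C)C2=C(OCC)C1 | intermediate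
16 | C11 allylic bromide | CC1=C(CBr)[C@@]2(C)CC[C@@H](O[Si](C)(C)C(C)(C)C)[C@](C)(CO[Si](C)(C)C(C)(C)C)C2=C(OCC)C1 | intermediate
17 | methyl acetoacetate | COC(=O)CC(C)=O | starting material
18 | dianion of methyl acetoacetate (sodium lithium salt) | COC(=O)[CH-]C(=O)[CH2-].[Na+].[Li+] | intermediate
19 | methyl 3α,19-bis(tert-butyldimethylsilyloxy)-6-ethoxy-13-oxo-16-norlabda-5,8-dien-15-oate | CC1=C(CCC(=O)CC(=O)OC)[C@@]2(C)CC[C@@H](O[Si](C)(C)C(C)(C)C)[C@](C)(CO[Si](C)(C)C(C)(C)C)C2=C(OCC)C1 | intermediate
20 | sodium (Z)-enolate of 19 | CC1=C(CC/C([O-])=C/C(=O)OC)[C@@]2(C)CC[C@@H](O[Si](C)(C)C(C)(C)C)[C@](C)(CO[Si](C)(C)C(C)(C)C)C2=C(OCC)C1.[Na+] | intermediate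
21 | methyl (13Z)-3α,19-bis(tert-butyldimethylsilyloxy)-13-(diethoxyphosphoryloxy)-6-ethoxy-16-norlabda-5,8,13-trien-15-oate | CC1=C(CC/C(OP(=O)(OCC)OCC)=C/C(=O)OC)[C@@]2(C)CC[C@@H](O[Si](C)(C)C(C)(C)C)[C@](C)(CO[Si](C)(C)C(C)(C)C)C2=C(OCC)C1 | intermediate
22 | methyl (13E)-3α,19-bis(tert-butyldimethylsilyloxy)-6-ethoxylabda-5,8,13-trien-15-oate | CC1=C(CC/C(C)=C/C(=O)OC)[C@@]2(C)CC[C@@H](O[Si](C)(C)C(C)(C)C)[C@](C)(CO[Si](C)(C)C(C)(C)C)C2=C(OCC)C1 | intermediate
23 | methyl (13E)-3α,19-bis(tert-butyldimethylsilyloxy)-6-oxo-5α-labda-8,13-dien-15-oate | CC1=C(CC/C(C)=C/C(=O)OC)[C@@]2(C)CC[C@@H](O[Si](C)(C)C(C)(C)C)[C@](C)(CO[Si](C)(C)C(C)(C)C)[C@@H]2C(=O)C1 | intermediate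
24 | methyl (13E)-3α,19-bis(tert-butyldimethylsilyloxy)-6β-hydroxylabda-8,13-dien-15-oate | CC1=C(CC/C(C)=C/C(=O)OC)[C@@]2(C)CC[C@@H](O[Si](C)(C)C(C)(C)C)[C@](C)(CO[Si](C)(C)C(C)(C)C)[C@@H]2[C@H](O)C1 | intermediate
25 | methyl (13E)-3α,6β,19-trihydroxylabda-8,13-dien-15-oate | CC1=C(CC/C(C)=C/C(=O)OC)[C@@]2(C)CC[C@@H](O)[C@](C)(CO)[C@@H]2[C@H](O)C1 | intermediate
26 | (13E)-3α,6β,19-trihydroxylabda-8,13-dien-15-oic acid (3R,4S,5R,6R,10S) | CC1=C(CC/C(C)=C/C(=O)O)[C@@]2(C)CC[C@@H](O)[C@](C)(CO)[C@@H]2[C@H](O)C1 | target

Total step count: 16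
Longest linear sequence: 16 steps (1 to 26)

**Steps most likely to fail**

Step 7 (Diels–Alder). The cycloaddition at the fully substituted C10 terminus with a β-methyl ynoate may be too slow, so that the [1,5]-hydrogen shift from C20 to C7 and thermal decay of the diene compete. At the temperature needed, shielding of the β-face by the axial C19 group may also be incomplete, giving poor facial selectivity. The fallback sets out from 11 and uses a halogen-activated dienophile. Methyl propiolate is brominated (NBS, AgNO3 cat., acetone) to methyl 3-bromopropiolate F1, which has the same polarisation as 12 but is far more dienophilic and should add at 25–60 °C, C7 bonding to the bromine-bearing carbon. This gives the 8-bromo analogue of 13, methyl (5S,6R,8aS)-2-bromo-6-[(tert-butyldimethylsilyl)oxy]-5-{[(tert-butyldimethylsilyl)oxy]methyl}-4-ethoxy-5,8a-dimethyl-3,5,6,7,8,8a-hexahydronaphthalene-1-carboxylate F2. Addition–elimination of Me2CuLi at this β-bromo enoate (Et2O, −78 °C) replaces bromine by the C17 methyl and comes back to the route at 13.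

Step 2 (desymmetrising hydrogenation). The hydrogenation may not be confined to one enantiotopic carbonyl (low enantiomeric purity), may run on to triols, or the substrate may lose formaldehyde by retro-aldol cleavage. The fallback sets out from 3 and separates diastereocontrol from enantiocontrol. Hydroxyl-directed reduction with Me4NBH(OAc)3 in AcOH/MeCN at −30 °C delivers hydride intramolecularly from the C19 alkoxyborohydride and gives the same trans relationship, as 4 together with its enantiomer (2R,3S)-3-hydroxy-2-(hydroxymethyl)-2-methylcyclohexan-1-one F3. Bis-silylation as in step 3 gives 5 together with its enantiomer (2R,3S)-3-[(tert-butyldimethylsilyl)oxy]-2-{[(tert-butyldimethylsilyl)oxy]methyl}-2-methylcyclohexan-1-one F4. Preparative chromatography on a chiral stationary phase separates the two, and the route is rejoined at 5.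

Step 6 (Stille coupling). Oxidative addition and transmetalation at the tetrasubstituted triflate next to a quaternary carbon may be slow, so that reduction of the triflate, protodestannylation or hydrolysis of the enol ether take over. The fallback sets out from ketone 7 and builds the diene by carbonyl addition and dehydration. 1-Ethoxyvinyllithium (ethyl vinyl ether, t-BuLi, THF; CeCl3 to suppress enolisation) adds to the ketone to give the tertiary alcohol (2S,3R)-3-[(tert-butyldimethylsilyl)oxy]-2-{[(tert-butyldimethylsilyl)oxy]methyl}-1-(1-ethoxyethenyl)-2,6-dimethylcyclohexan-1-ol F5. Dehydration with the Burgess reagent under neutral conditions can only remove the single β-hydrogen on C10, because C4 is quaternary, and so comes back to the route at 11.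

**Further compounds**
F1 | step 7 | methyl 3-bromopropiolate | COC(=O)C#CBr
F2 | step 7 | methyl (5S,6R,8aS)-2-bromo-6-[(tert-butyldimethylsilyl)oxy]-5-{[(tert-butyldimethylsilyl)oxy]methyl}-4-ethoxy-5,8a-dimethyl-3,5,6,7,8,8a-hexahydronaphthalene-1-carboxylate | BrC1=C(C(=O)OC)[C@@]2(C)CC[C@@H](O[Si](C)(C)C(C)(C)C)[C@](C)(CO[Si](C)(C)C(C)(C)C)C2=C(OCC)C1
F3 | step 2 | (2R,3S)-3-hydroxy-2-(hydroxymethyl)-2-methylcyclohexan-1-one | O=C1CCC[C@H](O)[C@@]1(C)CO
F4 | step 2 | (2R,3S)-3-[(tert-butyldimethylsilyl)oxy]-2-{[(tert-butyldimethylsilyl)oxy]methyl}-2-methylcyclohexan-1-one | O=C1CCC[C@H](O[Si](C)(C)C(C)(C)C)[C@@]1(C)CO[Si](C)(C)C(C)(C)C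
F5 | step 6 | (2S,3R)-3-[(tert-butyldimethylsilyl)oxy]-2-{[(tert-butyldimethylsilyl)oxy]methyl}-1-(1-ethoxyethenyl)-2,6-dimethylcyclohexan-1-ol | CCOC(=C)C1(O)C(C)CC[C@@H](O[Si](C)(C)C(C)(C)C)[C@]1(C)CO[Si](C)(C)C(C)(C)C
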